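The tetralin's saturated ring is disconnected at C2–C3, the one ring bond whose two carbons are plain methylenes, neither stereogenic nor aromatic. The trans-related C1 and C4 centres are therefore built independently on two ortho benzylic arms (C4 by asymmetric hydroboration, C1 by rhodium-catalysed arylation of furanone, C11 by trans hydroxymethylation), the arm termini are then tied through sulfur, and a Ramberg–Bäcklund contraction of the 1,5-disubstituted 3-benzothiepine 3,3-dioxide expels SO2 and forges C2=C3 in a single operation without disturbing C1 or C4. The precursor carries both side-chain alcohols as TBS ethers and the catechol as its bis-MOM ether, so that C7 carboxylation and a purely acidic unmasking can follow.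

Key step: step 20

Numbering used throughout (tetralin numbering of the target): C1 bears the side chain, C2 and C3 are the ring methylenes, C4 bears the methyl group, C4a/C8a are the fusion carbons, C5 and C6 bear the oxygens, C7 the carboxyl group, C8 is CH. Side chain: C11 (bears C20H2O), C12, C13, C14, C15 (bears CH3 and C16H2O).

Design remarks and assumptions:
- The catechol is carried as its bis(methoxymethyl) ether, not as methyl ethers. The acetals leave with dilute acid together with the silyl ethers, whereas a boron trihalide demethylation would threaten the primary silyl ethers and alcohols with bromide formation. The C6 acetal is also a strong director for lithiation at C7. The aryl starting material is therefore 2',3'-dihydroxyacetophenone.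
- The sulfide is oxidised with molybdate/H2O2, because an acidic peroxysulfate would attack primary TBS ethers. The ring alkene is reduced with diimide, because a palladium hydride could move the double bond into conjugation and erase C1 or C4.
- Assumption: the ligand antipodes in steps 3 and 7 are those expected to give the drawn configurations; the sense of induction would be confirmed on the first batch.
- Steps 11–14 make the side-chain phosphonium salt (second branch).

Step 1
Reactants: 1 2',3'-dihydroxyacetophenone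
Product: 2 1-[2,3-bis(methoxymethoxy)phenyl]ethan-1-one
Conditions: MOMCl (3 equiv), i-Pr2NEt (4 equiv), DMAP (cat.), CH2Cl2, 0 °C → 40 °C
Reagents that add atoms: chloromethyl methyl ether, COCCl
Why: Double O-alkylation of the phenols by the α-chloro ether gives the two methoxymethyl acetals, and gentle heating with excess reagent should also convert the carbonyl-chelated 2'-hydroxyl.

Step 2
Reactants: 2 1-[2,3-bis(methoxymethoxy)phenyl]ethan-1-one
Product: 3 1,2-bis(methoxymethoxy)-3-(prop-1-en-2-yl)benzene
Conditions: Ph3PCH3Br (1.5 equiv), KOtBu (1.45 equiv), THF, 0 °C → rt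
Reagents that add atoms: methyltriphenylphosphonium bromide, C[P+](c1ccccc1)(c1ccccc1)c1ccccc1.[Br-]
Why: Wittig methylenation of the aryl methyl ketone with the non-stabilised ylide is reliable for ortho-substituted acetophenones, and the acetal ethers are inert to the basic conditions.

Step 3
Reactants: 3 1,2-bis(methoxymethoxy)-3-(prop-1-en-2-yl)benzene
Product: 5 (2S)-2-[2,3-bis(methoxymethoxy)phenyl]propan-1-ol, via pinacol boronate 4 (not isolated)
Conditions: chiral iminopyridine–oxazoline CoCl2 complex (2 mol %, antipode for the S product), NaBHEt3 (4 mol %), HBpin (1.2 equiv), THF, rt; then 3 M NaOH, 30% H2O2, 0 °C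
Reagents that add atoms: hydrogen peroxide, OO
Why: Catalyst-controlled anti-Markovnikov hydroboration of the 1,1-disubstituted aryl alkene (an established cobalt-catalysed asymmetric reaction of α-methylstyrenes) places boron on the terminal carbon while the chiral ligand selects the alkene face for hydrogen delivery to the benzylic carbon, which sets C4; oxidation of the C–B bond with retention then gives the S primary alcohol.

Step 4
Reactants: 5 (2S)-2-[2,3-bis(methoxymethoxy)phenyl]propan-1-ol
Product: 6 1-[(2S)-1-(benzyloxy)propan-2-yl]-2,3-bis(methoxymethoxy)benzene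
Conditions: NaH, BnBr, n-Bu4NI (cat.), THF, 0 °C → rt
Reagents that add atoms: benzyl bromide, BrCc1ccccc1
Why: Williamson etherification masks the C3 oxygen with a group that survives the organolithium, enolate and hydride steps and later falls off during the hydrogenation of step 16.

Step 5
Reactants: 6 1-[(2S)-1-(benzyloxy)propan-2-yl]-2,3-bis(methoxymethoxy)benzene
Product: 7 2-[(2S)-1-(benzyloxy)propan-2-yl]-1-bromo-3,4-bis(methoxymethoxy)benzene
Conditions: NBS (1.05 equiv), MeCN, 0 °C → rt, dark
Reagents that add atoms: N-bromosuccinimide, O=C1CCC(=O)N1Br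
Why: Electrophilic aromatic bromination should occur para to the C6 acetal oxygen (at C8a, also ortho to the alkyl group), because the C5 acetal is flanked on both sides and twisted out of conjugation so that the unhindered C6 oxygen dominates the directing effect, while the benzyl ring is far less activated.

Step 6
Reactants: 7 2-[(2S)-1-(benzyloxy)propan-2-yl]-1-bromo-3,4-bis(methoxymethoxy)benzene
Product: 10 {2-[(2S)-1-(benzyloxy)propan-2-yl]-3,4-bis(methoxymethoxy)phenyl}boronic acid, via aryllithium 8 (not isolated), via lithium triisopropoxyborate 9 (not isolated)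
Conditions: n-BuLi (1.1 equiv), THF, −78 °C; B(Oi-Pr)3 (1.5 equiv), −78 °C → rt; H2O, then aq. NH4Cl to pH 6
Reagents that add atoms: triisopropyl borate, CC(C)OB(OC(C)C)OC(C)C; water, O
Why: Lithium–bromine exchange at −78 °C, trapping of the aryllithium with the borate ester and mild hydrolysis give the boronic acid without touching the acetals or the C4 stereocentre, which is not acidic.

Step 7
Reactants: 10 {2-[(2S)-1-(benzyloxy)propan-2-yl]-3,4-bis(methoxymethoxy)phenyl}boronic acid; 11 furan-2(5H)-one
Product: 12 (4S)-4-{2-[(2S)-1-(benzyloxy)propan-2-yl]-3,4-bis(methoxymethoxy)phenyl}dihydrofuran-2(3H)-one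
Conditions: [Rh(OH)((S)-BINAP)]2 (2.5 mol %), 11 (3 equiv), dioxane/H2O (10:1), 50 °C
Reagents that add atoms: none
Why: Hayashi–Miyaura rhodium-catalysed asymmetric 1,4-addition: transmetalation gives an arylrhodium(I) that inserts the butenolide C=C on the face selected by the bisphosphine (the S ligand is expected to give the S lactone by the usual model for cyclic enones and lactones), water protonates the rhodium enolate, and C1 is thereby set under catalyst control independently of C4.

Step 8
Reactants: 12 (4S)-4-aryl lactone from step 7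
Product: 14 (3S,4S)-4-{2-[(2S)-1-(benzyloxy)propan-2-yl]-3,4-bis(methoxymethoxy)phenyl}-3-(hydroxymethyl)dihydrofuran-2(3H)-one (3,4-trans), via lithium enolate 13 (not isolated)
Conditions: LDA (commercial solution, 1.1 equiv), THF, −78 °C; CH2O (gas, from cracked paraformaldehyde), −78 → −40 °C; aq. NH4Cl
Reagents that add atoms: formaldehyde, C=O
Why: Aldol addition of the lactone enolate to monomeric formaldehyde takes place on the face anti to the neighbouring C1 aryl group, so the hydroxymethyl group (C20) ends up trans to the aryl ring, which is the S configuration at C11 required by the target once the lactone carbonyl becomes C12.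

Step 9
Reactants: 14 trans-hydroxymethyl lactone
Product: 15 (3S,4S)-4-{2-[(2S)-1-(benzyloxy)propan-2-yl]-3,4-bis(methoxymethoxy)phenyl}-3-{[(tert-butyldimethylsilyl)oxy]methyl}dihydrofuran-2(3H)-one
Conditions: TBSCl, imidazole, DMF, 0 °C → rt
Reagents that add atoms: tert-butyldimethylsilyl chloride, CC(C)(C)[Si](C)(C)Cl
Why: Imidazole-promoted silylation of the primary alcohol blocks retro-aldol and elimination pathways and distinguishes C20–O from the C2 oxygen still held in the lactone.

Step 10
Reactants: 15 silylated lactone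
Product: 16 (3S,4S)-4-{2-[(2S)-1-(benzyloxy)propan-2-yl]-3,4-bis(methoxymethoxy)phenyl}-3-{[(tert-butyldimethylsilyl)oxy]methyl}tetrahydrofuran-2-ol (lactol; both anomers)
Conditions: DIBAL-H (1.2 equiv), CH2Cl2, −78 °C; Rochelle salt work-up
Reagents that add atoms: none
Why: Partial reduction of a lactone: at −78 °C hydride addition stops at the tetrahedral aluminium hemiacetal, which gives the lactol on work-up.

Step 11
Reactants: 17 methyl (S)-3-hydroxy-2-methylpropanoate (Roche ester)
Product: 18 methyl (S)-3-[(tert-butyldimethylsilyl)oxy]-2-methylpropanoate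
Conditions: TBSCl, imidazole, CH2Cl2, rt
Reagents that add atoms: tert-butyldimethylsilyl chloride, CC(C)(C)[Si](C)(C)Cl
Why: Silylation of the primary alcohol; this oxygen becomes C16–O, so the S configuration of the ester maps onto R at C15 once the ester carbon has been turned into C14.

Step 12
Reactants: 18 silylated Roche ester
Product: 19 (R)-3-[(tert-butyldimethylsilyl)oxy]-2-methylpropan-1-ol
Conditions: DIBAL-H (2.3 equiv), CH2Cl2, −78 → 0 °C; Rochelle salt work-up
Reagents that add atoms: none
Why: Hydride reduction of the ester to the primary alcohol proceeds without enolisation, so the stereocentre is not at risk.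

Step 13
Reactants: 19 (R)-3-[(tert-butyldimethylsilyl)oxy]-2-methylpropan-1-ol
Product: 20 (S)-tert-butyl(3-iodo-2-methylpropoxy)dimethylsilane
Conditions: I2, PPh3, imidazole, CH2Cl2, 0 °C → rt
Reagents that add atoms: iodine, II
Why: Appel-type iodination (displacement of an alkoxyphosphonium by iodide) at the primary carbon leaves the adjacent stereocentre untouched.

Step 14
Reactants: 20 (S)-tert-butyl(3-iodo-2-methylpropoxy)dimethylsilane
Product: 21 [(3R)-4-[(tert-butyldimethylsilyl)oxy]-3-methylbutyl]triphenylphosphonium iodide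
Conditions: Ph3PCH3Br (1.3 equiv), n-BuLi (1.25 equiv), THF, 0 °C; then 20, 0 °C → rt
Reagents that add atoms: methyltriphenylphosphonium bromide, C[P+](c1ccccc1)(c1ccccc1)c1ccccc1.[Br-]
Why: C-Alkylation of methylenetriphenylphosphorane by the primary iodide (SN2) inserts the missing carbon C13 and delivers the homologated phosphonium salt directly, a known way of lengthening an alkyl iodide into a Wittig salt.

Step 15
Reactants: 16 lactol; 21 phosphonium iodide
Product: 23 (2S,3S,4Z,7R)-2-{2-[(2S)-1-(benzyloxy)propan-2-yl]-3,4-bis(methoxymethoxy)phenyl}-8-[(tert-butyldimethylsilyl)oxy]-3-{[(tert-butyldimethylsilyl)oxy]methyl}-7-methyloct-4-en-1-ol, via phosphorus ylide 22 (not isolated)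
Conditions: 21 (2.5 equiv), KHMDS (commercial, 2.4 equiv), THF, −78 → 0 °C; then 16, −78 °C → rt
Reagents that add atoms: none
Why: Wittig olefination of the lactol through its open hydroxy-aldehyde form with the non-stabilised ylide forms C12=C13 (Z expected, geometry irrelevant because it is hydrogenated next) and frees the C2 hydroxyl; excess ylide serves as base for the lactol OH, and a lithium-free ylide at low temperature limits enolisation at C11.

Step 16
Reactants: 23 Z-alkene alcohol
Product: 24 (2S,3S,7R)-8-[(tert-butyldimethylsilyl)oxy]-3-{[(tert-butyldimethylsilyl)oxy]methyl}-2-{2-[(2S)-1-hydroxypropan-2-yl]-3,4-bis(methoxymethoxy)phenyl}-7-methyloctan-1-ol (C2/C3 diol)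
Conditions: H2 (1 atm), 10% Pd/C, NaHCO3 (solid), EtOAc/EtOH (1:1), rt
Reagents that add atoms: none
Why: Heterogeneous hydrogenation saturates C12=C13 and hydrogenolysis of the benzyl ether frees the C3 hydroxyl in the same operation, while TBS and MOM ethers are inert in the buffered medium.

Step 17
Reactants: 24 C2/C3 diol
Product: 25 C2/C3 dimesylate of 24 (both primary alcohols as methanesulfonates; 2S,3S,7R and 2S in the aryl arm)
Conditions: MsCl (2.5 equiv), Et3N (3 equiv), CH2Cl2, 0 °C
Reagents that add atoms: methanesulfonyl chloride, CS(Cl)(=O)=O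
Why: Sulfonylation of both primary alcohols converts C2–O and C3–O into leaving groups, and the silyl and acetal ethers are stable to MsCl/Et3N.

Step 18
Reactants: 25 dimesylate
Product: 26 (1S,5S)-1-[(2S,6R)-1,7-bis[(tert-butyldimethylsilyl)oxy]-6-methylheptan-2-yl]-6,7-bis(methoxymethoxy)-5-methyl-1,2,4,5-tetrahydro-3-benzothiepine
Conditions: Na2S·9H2O (1.5 equiv), DMF, 0.01 M, 50 °C, slow addition of 25
Reagents that add atoms: sodium sulfide, [Na+].[Na+].[S-2]
Why: Two SN2 displacements of primary mesylates by sulfide, the second one intramolecular (7-exo-tet) and favoured by the ortho-phenylene tether and high dilution; neither stereocentre is at a reacting carbon.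

Step 19
Reactants: 26 benzothiepine
Product: 28 (1S,5S)-1-[(2S,6R)-1,7-bis[(tert-butyldimethylsilyl)oxy]-6-methylheptan-2-yl]-6,7-bis(methoxymethoxy)-5-methyl-1,2,4,5-tetrahydro-3-benzothiepine 3,3-dioxide, via sulfoxide 27 (not isolated)
Conditions: (NH4)6Mo7O24·4H2O (10 mol %), 30% H2O2 (4 equiv), EtOH/THF, 0 °C → rt
Reagents that add atoms: hydrogen peroxide, OO
Why: Molybdate-catalysed peroxide oxidation takes the sulfide through the sulfoxide to the sulfone under nearly neutral conditions that should leave TBS ethers, MOM acetals and the electron-rich arene intact.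

Step 20
Reactants: 28 benzothiepine 3,3-dioxide
Product: 31 (1S,4R)-1-[(2S,6R)-1,7-bis[(tert-butyldimethylsilyl)oxy]-6-methylheptan-2-yl]-5,6-bis(methoxymethoxy)-4-methyl-1,4-dihydronaphthalene, via alpha-bromo sulfone 29 (not isolated), via episulfone 30 (not isolated)
Conditions: KOH on alumina (excess), CBr2F2 (4 equiv), t-BuOH/CH2Cl2 (1:1), 0 °C → rt, argon; filtered, concentrated cold, used at once
Reagents that add atoms: none
Why: Alumina-supported KOH removes a proton next to sulfur (at C2 or C3; either choice converges on the same alkene) and the carbanion takes bromine from CBr2F2 to give α-bromo sulfone 29; a second deprotonation on the other side of sulfur then expels bromide in a 1,3-elimination that joins C2 to C3 as thiirane dioxide 30, which sheds SO2 in a cheletropic step to leave the C2=C3 double bond. This is the Ramberg–Bäcklund reaction in its one-pot halogenative form, the established way to contract saturated cyclic sulfones (thiepane dioxides to cyclohexenes). The only ring closure is the 3-exo-tet displacement to the episulfone; loss of SO2 turns the seven-membered sulfone into the six-membered carbocycle, where the alkene can only be cis. No stereocentre is created: C1 and C4 are β to sulfur, are not deprotonated at any stage, and keep the trans relation set in steps 3 and 7. No regio- or stereoselectivity is required; what must be secured is the survival of the doubly activated C1–H and C4–H of 31, for which the heterogeneous base, low temperature, exclusion of air and immediate reduction (step 21) are chosen, while the difluorocarbene released from the reagent should be too unreactive to add to the new alkene.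

Step 21
Reactants: 31 1,4-dihydronaphthalene
Product: 32 (1S,4R)-1-[(2S,6R)-1,7-bis[(tert-butyldimethylsilyl)oxy]-6-methylheptan-2-yl]-5,6-bis(methoxymethoxy)-4-methyl-1,2,3,4-tetrahydronaphthalene
Conditions: 2-nitrobenzenesulfonyl hydrazide (5 equiv), Et3N, CH2Cl2, rt
Reagents that add atoms: none
Why: Diimide transfers two hydrogens to the cis-disubstituted alkene in a concerted syn fashion with no metal hydride involved, so the double bond cannot migrate toward C1 or C4 and both stereocentres are preserved.

Step 22
Reactants: 32 tetralin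
Product: 34 (5R,8S)-8-[(2S,6R)-1,7-bis[(tert-butyldimethylsilyl)oxy]-6-methylheptan-2-yl]-3,4-bis(methoxymethoxy)-5-methyl-5,6,7,8-tetrahydronaphthalene-2-carboxylic acid, via C7 aryllithium 33 (not isolated)
Conditions: n-BuLi (1.5 equiv), TMEDA (1.5 equiv), THF, −20 → 0 °C; CO2 (gas), −78 °C → rt; cold 1 M HCl to pH 3, extracted at once
Reagents that add atoms: carbon dioxide, O=C=O
Why: Directed ortho-metalation: C7 is the only ring position ortho to an acetal oxygen (the C6 OMOM group), so coordination-assisted lithiation should occur there and not at C8 or the tertiary benzylic C–H bonds, and the aryllithium is carboxylated by CO2.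

Step 23
Reactants: 34 protected acid
Product: 35 (5R,8S)-8-[(2S,6R)-1,7-dihydroxy-6-methylheptan-2-yl]-3,4-dihydroxy-5-methyl-5,6,7,8-tetrahydronaphthalene-2-carboxylic acid
Conditions: 2 M HCl in MeOH/THF (1:1), rt, argon
Reagents that add atoms: none
Why: Acid-catalysed acetal exchange removes both MOM groups (the formaldehyde unit is trapped by the solvent as dimethoxymethane) and solvolysis cleaves both primary silyl ethers in the same pot, while room temperature should keep Fischer esterification of the hydrogen-bonded salicylic acid negligible.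

Step 24
Reactants: 35 tetraol acid
Product: 37 (5R,8S)-3,4-diacetoxy-8-[(2S,6R)-1,7-diacetoxy-6-methylheptan-2-yl]-5-methyl-5,6,7,8-tetrahydronaphthalene-2-carboxylic acid, via mixed anhydride 36 (not isolated)
Conditions: Ac2O (excess), pyridine, DMAP (cat.), 0 °C → rt; then THF/aq. NaHCO3, rt; acidified to pH 3
Reagents that add atoms: acetic anhydride, CC(=O)OC(C)=O
Why: DMAP-catalysed acylation esterifies the two primary alcohols and both phenols, and the carboxyl group, transiently converted into a mixed anhydride, is restored by the aqueous bicarbonate work-up.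

Step 25
Reactants: 37 tetraacetate acid
Product: 38 (5R,8S)-8-[(2S,6R)-1,7-diacetoxy-6-methylheptan-2-yl]-3,4-dihydroxy-5-methyl-5,6,7,8-tetrahydronaphthalene-2-carboxylic acid (target)
Conditions: NH4OAc (8 equiv), MeOH, rt
Reagents that add atoms: none
Why: Chemoselective transesterification: phenolic acetates (phenoxide leaving groups, here further activated by the neighbouring carboxylate and catechol oxygen) are cleaved by buffered methanol far faster than primary alkyl acetates, so only the C5 and C6 esters are removed.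

Compound list

1 | 2',3'-dihydroxyacetophenone | CC(=O)c1cccc(O)c1O | starting material
2 | 1-[2,3-bis(methoxymethoxy)phenyl]ethan-1-one | CC(=O)c1cccc(OCOC)c1OCOC | intermediate
3 | 1,2-bis(methoxymethoxy)-3-(prop-1-en-2-yl)benzene | C=C(C)c1cccc(OCOC)c1OCOC | intermediate
4 | 2-{(2R)-2-[2,3-bis(methoxymethoxy)phenyl]propyl}-4,4,5,5-tetramethyl-1,3,2-dioxaborolane | CC1(C)OB(C[C@@H](C)c2cccc(OCOC)c2OCOC)OC1(C)C | intermediate (not isolated)
5 | (2S)-2-[2,3-bis(methoxymethoxy)phenyl]propan-1-ol | OC[C@@H](C)c1cccc(OCOC)c1OCOC | intermediate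
6 | 1-[(2S)-1-(benzyloxy)propan-2-yl]-2,3-bis(methoxymethoxy)benzene | C[C@H](COCc1ccccc1)c1cccc(OCOC)c1OCOC | intermediate
7 | 2-[(2S)-1-(benzyloxy)propan-2-yl]-1-bromo-3,4-bis(methoxymethoxy)benzene | C[C@H](COCc1ccccc1)c1c(Br)ccc(OCOC)c1OCOC | intermediate
8 | {2-[(2S)-1-(benzyloxy)propan-2-yl]-3,4-bis(methoxymethoxy)phenyl}lithium | C[C@H](COCc1ccccc1)c1c([Li])ccc(OCOC)c1OCOC | intermediate (not isolated)
9 | lithium {2-[(2S)-1-(benzyloxy)propan-2-yl]-3,4-bis(methoxymethoxy)phenyl}tri(propan-2-yloxy)borate | [Li+].C[C@H](COCc1ccccc1)c1c([B-](OC(C)C)(OC(C)C)OC(C)C)ccc(OCOC)c1OCOC | intermediate (not isolated)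
10 | {2-[(2S)-1-(benzyloxy)propan-2-yl]-3,4-bis(methoxymethoxy)phenyl}boronic acid | C[C@H](COCc1ccccc1)c1c(B(O)O)ccc(OCOC)c1OCOC | intermediate
11 | furan-2(5H)-one | O=C1C=CCO1 | starting material
12 | (4S)-4-{2-[(2S)-1-(benzyloxy)propan-2-yl]-3,4-bis(methoxymethoxy)phenyl}dihydrofuran-2(3H)-one | O=C1C[C@@H](c2ccc(OCOC)c(OCOC)c2[C@H](C)COCc2ccccc2)CO1 | intermediate
13 | lithium enolate of 12 (O-lithiated at the lactone carbonyl, C11=C12 enolate, 4S) | [Li]OC1=C[C@@H](c2ccc(OCOC)c(OCOC)c2[C@H](C)COCc2ccccc2)CO1 | intermediate (not isolated)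
14 | (3S,4S)-4-{2-[(2S)-1-(benzyloxy)propan-2-yl]-3,4-bis(methoxymethoxy)phenyl}-3-(hydroxymethyl)dihydrofuran-2(3H)-one | O=C1[C@H](CO)[C@@H](c2ccc(OCOC)c(OCOC)c2[C@H](C)COCc2ccccc2)CO1 | intermediate
15 | (3S,4S)-4-{2-[(2S)-1-(benzyloxy)propan-2-yl]-3,4-bis(methoxymethoxy)phenyl}-3-{[(tert-butyldimethylsilyl)oxy]methyl}dihydrofuran-2(3H)-one | O=C1[C@H](CO[Si](C)(C)C(C)(C)C)[C@@H](c2ccc(OCOC)c(OCOC)c2[C@H](C)COCc2ccccc2)CO1 | intermediate
16 | (3S,4S)-4-{2-[(2S)-1-(benzyloxy)propan-2-yl]-3,4-bis(methoxymethoxy)phenyl}-3-{[(tert-butyldimethylsilyl)oxy]methyl}tetrahydrofuran-2-ol (anomeric mixture) | OC1[C@H](CO[Si](C)(C)C(C)(C)C)[C@@H](c2ccc(OCOC)c(OCOC)c2[C@H](C)COCc2ccccc2)CO1 | intermediate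
17 | methyl (S)-3-hydroxy-2-methylpropanoate (Roche ester) | COC(=O)[C@@H](C)CO | starting material
18 | methyl (S)-3-[(tert-butyldimethylsilyl)oxy]-2-methylpropanoate | COC(=O)[C@@H](C)CO[Si](C)(C)C(C)(C)C | intermediate
19 | (R)-3-[(tert-butyldimethylsilyl)oxy]-2-methylpropan-1-ol | OC[C@@H](C)CO[Si](C)(C)C(C)(C)C | intermediate
20 | (S)-tert-butyl(3-iodo-2-methylpropoxy)dimethylsilane | IC[C@@H](C)CO[Si](C)(C)C(C)(C)C | intermediate
21 | [(3R)-4-[(tert-butyldimethylsilyl)oxy]-3-methylbutyl]triphenylphosphonium iodide | [I-].c1ccccc1[P+](c1ccccc1)(c1ccccc1)CC[C@@H](C)CO[Si](C)(C)C(C)(C)C | intermediate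
22 | [(3R)-4-[(tert-butyldimethylsilyl)oxy]-3-methylbutylidene]triphenylphosphorane | c1ccccc1P(c1ccccc1)(c1ccccc1)=CC[C@@H](C)CO[Si](C)(C)C(C)(C)C | intermediate (not isolated)
23 | (2S,3S,4Z,7R)-2-{2-[(2S)-1-(benzyloxy)propan-2-yl]-3,4-bis(methoxymethoxy)phenyl}-8-[(tert-butyldimethylsilyl)oxy]-3-{[(tert-butyldimethylsilyl)oxy]methyl}-7-methyloct-4-en-1-ol | OC[C@H](c1ccc(OCOC)c(OCOC)c1[C@H](C)COCc1ccccc1)[C@@H](CO[Si](C)(C)C(C)(C)C)/C=C\C[C@@H](C)CO[Si](C)(C)C(C)(C)C | intermediate
24 | (2S,3S,7R)-8-[(tert-butyldimethylsilyl)oxy]-3-{[(tert-butyldimethylsilyl)oxy]methyl}-2-{2-[(2S)-1-hydroxypropan-2-yl]-3,4-bis(methoxymethoxy)phenyl}-7-methyloctan-1-ol | OC[C@H](c1ccc(OCOC)c(OCOC)c1[C@H](C)CO)[C@@H](CO[Si](C)(C)C(C)(C)C)CCC[C@@H](C)CO[Si](C)(C)C(C)(C)C | intermediate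
25 | bis(methanesulfonate) of diol 24 (mesylates on C2–O and C3–O) | CS(=O)(=O)OC[C@H](c1ccc(OCOC)c(OCOC)c1[C@H](C)COS(C)(=O)=O)[C@@H](CO[Si](C)(C)C(C)(C)C)CCC[C@@H](C)CO[Si](C)(C)C(C)(C)C | intermediate
26 | (1S,5S)-1-[(2S,6R)-1,7-bis[(tert-butyldimethylsilyl)oxy]-6-methylheptan-2-yl]-6,7-bis(methoxymethoxy)-5-methyl-1,2,4,5-tetrahydro-3-benzothiepine | CC(C)(C)[Si](C)(C)OC[C@H](C)CCC[C@H](CO[Si](C)(C)C(C)(C)C)[C@@H]1CSC[C@@H](C)c2c1ccc(OCOC)c2OCOC | intermediate
27 | 3-oxide of 26 (sulfoxide, configuration at sulfur not defined) | CC(C)(C)[Si](C)(C)OC[C@H](C)CCC[C@H](CO[Si](C)(C)C(C)(C)C)[C@@H]1CS(=O)C[C@@H](C)c2c1ccc(OCOC)c2OCOC | intermediate (not isolated)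
28 | (1S,5S)-1-[(2S,6R)-1,7-bis[(tert-butyldimethylsilyl)oxy]-6-methylheptan-2-yl]-6,7-bis(methoxymethoxy)-5-methyl-1,2,4,5-tetrahydro-3-benzothiepine 3,3-dioxide (key-step precursor) | CC(C)(C)[Si](C)(C)OC[C@H](C)CCC[C@H](CO[Si](C)(C)C(C)(C)C)[C@@H]1CS(=O)(=O)C[C@@H](C)c2c1ccc(OCOC)c2OCOC | intermediate
29 | α-bromo derivative of sulfone 28 (drawn brominated at C3; the C2 isomer leads to the same alkene; CHBr configuration not defined) | CC(C)(C)[Si](C)(C)OC[C@H](C)CCC[C@H](CO[Si](C)(C)C(C)(C)C)[C@@H]1CS(=O)(=O)C(Br)[C@@H](C)c2c1ccc(OCOC)c2OCOC | intermediate (not isolated)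
30 | episulfone: thiirane 1,1-dioxide spanning C2 and C3 of the tetralin skeleton (cis-fused, configuration at C2/C3 not defined) | CC(C)(C)[Si](C)(C)OC[C@H](C)CCC[C@H](CO[Si](C)(C)C(C)(C)C)[C@@H]1C2C([C@@H](C)c3c1ccc(OCOC)c3OCOC)S2(=O)=O | intermediate (not isolated)
31 | (1S,4R)-1-[(2S,6R)-1,7-bis[(tert-butyldimethylsilyl)oxy]-6-methylheptan-2-yl]-5,6-bis(methoxymethoxy)-4-methyl-1,4-dihydronaphthalene (key-step product) | CC(C)(C)[Si](C)(C)OC[C@H](C)CCC[C@H](CO[Si](C)(C)C(C)(C)C)[C@@H]1C=C[C@@H](C)c2c1ccc(OCOC)c2OCOC | intermediate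
32 | (1S,4R)-1-[(2S,6R)-1,7-bis[(tert-butyldimethylsilyl)oxy]-6-methylheptan-2-yl]-5,6-bis(methoxymethoxy)-4-methyl-1,2,3,4-tetrahydronaphthalene | CC(C)(C)[Si](C)(C)OC[C@H](C)CCC[C@H](CO[Si](C)(C)C(C)(C)C)[C@@H]1CC[C@@H](C)c2c1ccc(OCOC)c2OCOC | intermediate
33 | C7-lithio derivative of 32 | CC(C)(C)[Si](C)(C)OC[C@H](C)CCC[C@H](CO[Si](C)(C)C(C)(C)C)[C@@H]1CC[C@@H](C)c2c1cc([Li])c(OCOC)c2OCOC | intermediate (not isolated)
34 | (5R,8S)-8-[(2S,6R)-1,7-bis[(tert-butyldimethylsilyl)oxy]-6-methylheptan-2-yl]-3,4-bis(methoxymethoxy)-5-methyl-5,6,7,8-tetrahydronaphthalene-2-carboxylic acid | CC(C)(C)[Si](C)(C)OC[C@H](C)CCC[C@H](CO[Si](C)(C)C(C)(C)C)[C@@H]1CC[C@@H](C)c2c1cc(C(=O)O)c(OCOC)c2OCOC | intermediate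
35 | (5R,8S)-8-[(2S,6R)-1,7-dihydroxy-6-methylheptan-2-yl]-3,4-dihydroxy-5-methyl-5,6,7,8-tetrahydronaphthalene-2-carboxylic acid | OC[C@H](C)CCC[C@H](CO)[C@@H]1CC[C@@H](C)c2c1cc(C(=O)O)c(O)c2O | intermediate
36 | mixed acetic anhydride of tetraacetate 37 (at the C7 carboxyl group) | CC(=O)OC[C@H](C)CCC[C@H](COC(C)=O)[C@@H]1CC[C@@H](C)c2c1cc(C(=O)OC(C)=O)c(OC(C)=O)c2OC(C)=O | intermediate (not isolated)
37 | (5R,8S)-3,4-diacetoxy-8-[(2S,6R)-1,7-diacetoxy-6-methylheptan-2-yl]-5-methyl-5,6,7,8-tetrahydronaphthalene-2-carboxylic acid | CC(=O)OC[C@H](C)CCC[C@H](COC(C)=O)[C@@H]1CC[C@@H](C)c2c1cc(C(=O)O)c(OC(C)=O)c2OC(C)=O | intermediate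
38 | (5R,8S)-8-[(2S,6R)-1,7-diacetoxy-6-methylheptan-2-yl]-3,4-dihydroxy-5-methyl-5,6,7,8-tetrahydronaphthalene-2-carboxylic acid (CNP0245723.1) | CC(=O)OC[C@H](C)CCC[C@H](COC(C)=O)[C@@H]1CC[C@@H](C)c2c1cc(C(=O)O)c(O)c2O | target

Total step count: 25. Longest linear sequence: 21 steps (steps 1–10 and 15–25; steps 11–14 form the side-chain branch).

Steps most likely to fail

1. Step 20 (Ramberg–Bäcklund contraction). What may go wrong: over-bromination of the two α-methylenes, which diverts the sulfone into fragmentation instead of episulfone formation, and base-promoted migration of the new double bond into conjugation or air oxidation of the dihydronaphthalene, either of which erases C1 or C4. The fallback builds the same C2–C3 bond by carbanion alkylation instead of sulfur extrusion; it sets out from alkene alcohol 23 and comes back at tetralin 32. The free C2 hydroxyl of 23 is converted with diphenyl disulfide and tributylphosphine into the C2 phenyl thioether F1, which molybdate/H2O2 oxidises to the C2 phenyl sulfone F2 without touching the C12=C13 alkene. Hydrogenation over Pd/C then saturates the alkene and removes the benzyl group to give the sulfone alcohol F3, and iodine/PPh3/imidazole turns the C3 hydroxyl into the C3 iodide F4. KHMDS in THF at −78 °C generates the α-sulfonyl carbanion at C2, which closes the ring by 6-exo-tet displacement of iodide to the 2-(phenylsulfonyl)tetralin F5. Sodium amalgam in phosphate-buffered methanol removes the sulfonyl group and gives 32; C1 and C4 are never α to an anion or a carbonyl on this path.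

2. Step 7 (rhodium-catalysed arylation of furanone). What may go wrong: slow transmetalation and insertion of the ortho-branched, electron-rich arylrhodium, so that protodeboronation and base-induced loss of the furanone outrun the addition, and incomplete catalyst control next to the C4 centre. The fallback separates C–C bond formation from stereocontrol; it sets out from boronic acid 10 and comes back at lactone 12. Suzuki–Miyaura coupling of 10 with 4-bromofuran-2(5H)-one (Pd(OAc)2/SPhos, KF, THF/H2O) gives the 4-aryl butenolide F6. Copper hydride-catalysed enantioselective 1,4-reduction of F6 (Cu(OAc)2, p-tol-BINAP antipode selected for the S product, polymethylhydrosiloxane, t-BuOH) then sets C1 and delivers 12.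

3. Step 3 (asymmetric hydroboration). What may go wrong: insufficient face discrimination for an ortho-alkoxy α-methylstyrene (twisted arene, possible binding of cobalt by the acetal), which would carry the C4 epimer forward as a hard-to-separate diastereomer series. The fallback replaces catalyst control by kinetic resolution; it sets out from styrene 3 and comes back at alcohol 5. Hydroboration of 3 with 9-BBN gives the B-alkyl-9-borabicyclononane F7, and NaOH/H2O2 oxidises it to the racemic 2-arylpropan-1-ol F8. Lipase-catalysed transesterification with vinyl acetate (Burkholderia cepacia lipase, t-BuOMe, low temperature), a known resolution of 2-arylpropan-1-ols, is expected to acylate the S enantiomer preferentially. The separated S acetate F9 is methanolysed (K2CO3, MeOH) to give 5; should the enzyme show the opposite sense, the S alcohol would be taken from the unreacted fraction instead.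

Further compounds

F1 | step 20 | phenyl thioether of 23 at C2 (C2–SPh in place of C2–OH; Z-alkene and benzyl ether retained) | c1ccccc1SC[C@H](c2ccc(OCOC)c(OCOC)c2[C@H](C)COCc3ccccc3)[C@@H](CO[Si](C)(C)C(C)(C)C)/C=C\C[C@@H](C)CO[Si](C)(C)C(C)(C)C
F2 | step 20 | C2 phenyl sulfone corresponding to F1 | O=S(=O)(c1ccccc1)C[C@H](c2ccc(OCOC)c(OCOC)c2[C@H](C)COCc3ccccc3)[C@@H](CO[Si](C)(C)C(C)(C)C)/C=C\C[C@@H](C)CO[Si](C)(C)C(C)(C)C
F3 | step 20 | saturated C2 phenyl sulfone with free C3 hydroxyl | O=S(=O)(c1ccccc1)C[C@H](c2ccc(OCOC)c(OCOC)c2[C@H](C)CO)[C@@H](CO[Si](C)(C)C(C)(C)C)CCC[C@@H](C)CO[Si](C)(C)C(C)(C)C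
F4 | step 20 | saturated C2 phenyl sulfone with C3 iodide | O=S(=O)(c1ccccc1)C[C@H](c2ccc(OCOC)c(OCOC)c2[C@H](C)CI)[C@@H](CO[Si](C)(C)C(C)(C)C)CCC[C@@H](C)CO[Si](C)(C)C(C)(C)C
F5 | step 20 | 2-(phenylsulfonyl) derivative of tetralin 32 (configuration at C2 not defined) | CC(C)(C)[Si](C)(C)OC[C@H](C)CCC[C@H](CO[Si](C)(C)C(C)(C)C)[C@@H]1C(S(=O)(=O)c3ccccc3)C[C@@H](C)c2c1ccc(OCOC)c2OCOC
F6 | step 7 | 4-{2-[(2S)-1-(benzyloxy)propan-2-yl]-3,4-bis(methoxymethoxy)phenyl}furan-2(5H)-one | O=C1C=C(c2ccc(OCOC)c(OCOC)c2[C@H](C)COCc3ccccc3)CO1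
F7 | step 3 | 9-{2-[2,3-bis(methoxymethoxy)phenyl]propyl}-9-borabicyclo[3.3.1]nonane (racemic) | CC(CB1C2CCCC1CCC2)c1cccc(OCOC)c1OCOC
F8 | step 3 | racemic 2-[2,3-bis(methoxymethoxy)phenyl]propan-1-ol | CC(CO)c1cccc(OCOC)c1OCOC
F9 | step 3 | (2S)-2-[2,3-bis(methoxymethoxy)phenyl]propyl acetate | CC(=O)OC[C@@H](C)c1cccc(OCOC)c1OCOC
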